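| flask | acidic substrate | electrophile | capture agent | solid base | remark | time |
|---|---|---|---|---|---|---|
| alder | 20 mM | 36 mM | 28 mM | 20 mM | run made earlier |  |
| larch | 20 mM | 36 mM | 61 mM | 20 mM | run made earlier |  |
| east | 20 mM | 36.0 mM | 20.0 mM | 20.0 mM |  | 8.0 d |
| south-east | 20 mM | 36.0 mM | 40.0 mM | 20.0 mM |  | 8.0 d |

| run | time / d | acidic substrate / % | trapped intermediate / % | target / % | anion / % |
|---|---|---|---|---|---|
| alder | 0.417 | 93 | 0 | 4 | 0 |
| alder | 0.625 | 87 | 2 | 11 | 1 |
| alder | 1.04 | 78 | 4 | 17 | 0 |
| alder | 1.67 | 68 | 3 | 30 | 2 |
| alder | 2.50 | 53 | 4 | 43 | 1 |
| alder | 4.00 | 26 | 7 | 69 | 0 |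
| alder | 6.00 | 4 | 5 | 88 | 4 |
| larch | 0.417 | 91 | 1 | 6 | 5 |
| larch | 0.625 | 88 | 1 | 13 | 0 |
| larch | 1.04 | 79 | 4 | 17 | 0 |
| larch | 1.67 | 70 | 2 | 26 | 1 |
| larch | 2.50 | 54 | 5 | 42 | 3 |
| larch | 4.00 | 27 | 9 | 63 | 0 |
| larch | 6.00 | 6 | 15 | 85 | 0 |

(readings scatter by 1.5 percentage points)

- solid, in amounts per volume of the solution: solid base
- at the start none of the solid base is in solution

- which of these there is most of at the end, counted by the acidic substrate in it, east (anion / acidic substrate / target / trapped intermediate)
- which of these there is most of at the end, counted by the acidic substrate in it, south-east (anion / acidic substrate / target / trapped intermediate)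
- amount of the one of these that there is most of at the end, in percent of the acidic substrate charged, east
- amount of the one of these that there is most of at the end, in percent of the acidic substrate charged, south-east

- At the last larch reading, 6.00 d, stood 85% target, 15% trapped intermediate and 6% acidic substrate, which gives 5.67 target per trapped intermediate.
- For east and south-east we take it that the solid base turns acidic substrate into anion, and that each anion meets one of two partners: electrophile gives target, capture agent gives trapped intermediate.
- In larch, capture agent stood at 3.05 substrate charges, and electrophile, its charge less half the substrate charge as a mean, at 1.30.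
- That reading, which carries a scatter of 1.5 percentage points, gives 13.3 for the selectivity factor, the target made per trapped intermediate at equal electrophile and capture agent.
- By our reckoning east should make 17.3 target per trapped intermediate and south-east 8.64, so target takes 94.5% of reacted substrate in east and 89.6% in south-east.
- Do not add capture agent: south-east holds twice the capture agent of east, so by our reckoning its ratio is half of east's.
- Do not stop early: alder, with the same charges of acidic substrate and solid base, still read 4% acidic substrate at 6.00 d, and east and south-east run to 8.0 d.
- The forecast gives target at 94% in east and target at 90% in south-east, saying of the anion that “it partitions between electrophile” and capture agent.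

The flasks give target at 93.3% in east and target at 89.2% in south-east.

    acidic substrate + free base ⇌ protonated base + anion, settled at all times (K = 1.01)
    solid base ⇌ free base, rate k2*(cs2 - [free base]) while solid is left; crystals form when [free base] > cs2 (solubility = 2.00 mM, k = 0.0828 h⁻¹)
    anion + capture agent → trapped intermediate (k = 2.85 M⁻¹ h⁻¹)
    electrophile + anion → target (k = 41.5 M⁻¹ h⁻¹)

- In south-east at 2.57 d, anion goes to target 10 times as fast as to trapped intermediate, and at the end that flask holds 9.72 target per trapped intermediate against our 8.64. Carried to the neighbour flask, south-east with 8.0 mM solid base, where we take mean electrophile as its charge less half that solid base, the selectivity factor gives 10.6, and that flask holds 36.9% target and 3.12% trapped intermediate at 8.00 d, a ratio of 11.8.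

The runs come from a simulation from invented constants, noise included.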